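**Retrosynthetic overview**
1. Target 17 ⇐ silyl ether 16 ⇐ aldol condensation (exocyclic E C=C) of (R)-β-(3,4,5-trimethoxybenzyl)-γ-butyrolactone 11 with O-silylated syringaldehyde 13.
2. Lactone 11 ⇐ γ,δ-unsaturated ester 8 by alkene cleavage, reduction and ring closure; this is the only ring and it is closed after the key step.
3. Ester 8 ⇐ Johnson–Claisen [3,3] rearrangement of allylic alcohol 4 with triethyl orthoacetate 5: forms the C3–C4 bond and transfers the carbinol configuration to C4.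
4. Alcohol 4 ⇐ trans-reduction of alkynol 3 ⇐ benzylation of purchased (R)-but-3-yn-2-ol 1 with 3,4,5-trimethoxybenzyl bromide 2.

Assumption: the SMILES is read as (R) at C4 with an E-benzylidene (aryl trans to the lactone C=O); 1, 2, 5 and 12 are taken as catalogue compounds.

**Route**

Step 1
Reactants: 1 (R)-but-3-yn-2-ol; 2 3,4,5-trimethoxybenzyl bromide
Product: 3 (R)-5-(3,4,5-trimethoxyphenyl)pent-3-yn-2-ol
Conditions: CuI (20 mol %), Cs2CO3 (1.5 equiv), MeCN, N2, rt, 16 h
Reagents that add atoms: none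
Why: Copper-acetylide alkylation (Csp–Csp3 coupling) of the terminal alkyne with a reactive benzylic bromide under carbonate base tolerates the free secondary alcohol and does not touch the purchased carbinol stereocentre.

Step 2
Reactants: 3 (R)-5-(3,4,5-trimethoxyphenyl)pent-3-yn-2-ol
Product: 4 (2R,3E)-5-(3,4,5-trimethoxyphenyl)pent-3-en-2-ol
Conditions: LiAlH4 (2 equiv), THF, 0 °C → 50 °C, 3 h; H2O quench
Reagents that add atoms: none
Why: Hydroxyl-directed trans-hydroalumination of a propargylic alcohol (through a cyclic alkenylalanate) gives only the E-alkene and leaves the carbinol centre unchanged.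

Step 3
Reactants: 4 (2R,3E)-5-(3,4,5-trimethoxyphenyl)pent-3-en-2-ol; 5 triethyl orthoacetate
Product: 8 ethyl (3R,4E)-3-(3,4,5-trimethoxybenzyl)hex-4-enoate, via mixed orthoester 6 (not isolated), via ketene acetal 7 (not isolated)
Conditions: MeC(OEt)3 (6 equiv), EtCO2H (5 mol %), 140 °C, 4 h, EtOH distilled off
Reagents that add atoms: none
Why: Johnson–Claisen [3,3]-sigmatropic rearrangement through a chair transition state with the carbinol methyl equatorial forms the new C–C bond on the face of the departing C–O bond, so the (R)-carbinol/E-alkene pair gives the (R)-configured benzyl-bearing carbon and an E-propenyl group.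

Step 4
Reactants: 8 ethyl (3R,4E)-3-(3,4,5-trimethoxybenzyl)hex-4-enoate
Product: 11 (4R)-4-(3,4,5-trimethoxybenzyl)dihydrofuran-2(3H)-one, via aldehyde ester 9 (not isolated), via hydroxy ester 10 (not isolated)
Conditions: O3 (1.0 equiv, metered), CH2Cl2/MeOH 4:1, −78 °C; N2 purge; NaBH4 (4 equiv), −78 → 0 °C; then 2 M HCl to pH 2, rt, 2 h
Reagents that add atoms: ozone [O-][O+]=O
Why: Ozonolysis of the disubstituted alkene (much faster than attack on the trimethoxyarene) with immediate borohydride reduction gives the γ-hydroxy ester, which lactonises on acidification; cold in situ reduction keeps the α-formyl stereocentre from epimerising.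

Step 5
Reactants: 12 syringaldehyde
Product: 13 4-(tert-butyldimethylsilyloxy)-3,5-dimethoxybenzaldehyde
Conditions: TBSCl (1.2 equiv), imidazole (2.2 equiv), DMF, rt, 3 h
Reagents that add atoms: tert-butyldimethylsilyl chloride CC(C)(C)[Si](C)(C)Cl
Why: Imidazole-promoted O-silylation masks the acidic phenol so the aldehyde stays electrophilic toward a lactone enolate.

Step 6
Reactants: 11 (4R)-4-(3,4,5-trimethoxybenzyl)dihydrofuran-2(3H)-one; 13 4-(tert-butyldimethylsilyloxy)-3,5-dimethoxybenzaldehyde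
Product: 16 (3E,4R)-3-[4-(tert-butyldimethylsilyloxy)-3,5-dimethoxybenzylidene]-4-(3,4,5-trimethoxybenzyl)dihydrofuran-2(3H)-one, via lithium aldolate 14 (not isolated), via aldol acetate 15 (not isolated)
Conditions: LiN(SiMe3)2 (1.1 equiv), THF, −78 °C, 45 min; 13 (1.1 equiv), −78 °C, 1 h; Ac2O (1.5 equiv), −78 → 0 °C; DBU (3 equiv), rt, 6 h
Reagents that add atoms: none
Why: Lithium-enolate aldol addition anti to the C4 benzyl group, acetylation of the aldolate and DBU-promoted E1cB elimination give the conjugated benzylidene lactone with the thermodynamically preferred E geometry (aryl trans to C=O), while C4 is not deprotonated under these conditions.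

Step 7
Reactants: 16 (3E,4R)-3-[4-(tert-butyldimethylsilyloxy)-3,5-dimethoxybenzylidene]-4-(3,4,5-trimethoxybenzyl)dihydrofuran-2(3H)-one
Product: 17 (3E,4R)-3-(4-hydroxy-3,5-dimethoxybenzylidene)-4-(3,4,5-trimethoxybenzyl)dihydrofuran-2(3H)-one
Conditions: Bu4NF (1.1 equiv), AcOH (1.2 equiv), THF, 0 °C, 30 min
Reagents that add atoms: none
Why: Fluoride-mediated desilylation of the aryl silyl ether, buffered with acetic acid, frees the phenol without isomerising the alkene or affecting C4.

**Compound list**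
1 | (R)-but-3-yn-2-ol | C[C@@H](O)C#C | starting material
2 | 3,4,5-trimethoxybenzyl bromide, i.e. 5-(bromomethyl)-1,2,3-trimethoxybenzene | COc1cc(CBr)cc(OC)c1OC | starting material
3 | (R)-5-(3,4,5-trimethoxyphenyl)pent-3-yn-2-ol | C[C@@H](O)C#CCc1cc(OC)c(OC)c(OC)c1 | intermediate
4 | (2R,3E)-5-(3,4,5-trimethoxyphenyl)pent-3-en-2-ol | C[C@@H](O)/C=C/Cc1cc(OC)c(OC)c(OC)c1 | intermediate
5 | triethyl orthoacetate (1,1,1-triethoxyethane) | CCOC(C)(OCC)OCC | starting material
6 | mixed orthoester, 5-[(2E,4R)-4-(1,1-diethoxyethoxy)pent-2-en-1-yl]-1,2,3-trimethoxybenzene (not isolated) | CCOC(C)(OCC)O[C@H](C)/C=C/Cc1cc(OC)c(OC)c(OC)c1 | intermediate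
7 | ketene acetal, 5-[(2E,4R)-4-(1-ethoxyvinyloxy)pent-2-en-1-yl]-1,2,3-trimethoxybenzene (not isolated) | C=C(OCC)O[C@H](C)/C=C/Cc1cc(OC)c(OC)c(OC)c1 | intermediate
8 | ethyl (3R,4E)-3-(3,4,5-trimethoxybenzyl)hex-4-enoate | C/C=C/[C@@H](CC(=O)OCC)Cc1cc(OC)c(OC)c(OC)c1 | intermediate
9 | aldehyde ester, ethyl (3R)-3-formyl-4-(3,4,5-trimethoxyphenyl)butanoate (not isolated) | O=C[C@@H](CC(=O)OCC)Cc1cc(OC)c(OC)c(OC)c1 | intermediate
10 | hydroxy ester, ethyl (3R)-3-(hydroxymethyl)-4-(3,4,5-trimethoxyphenyl)butanoate (not isolated) | OC[C@@H](CC(=O)OCC)Cc1cc(OC)c(OC)c(OC)c1 | intermediate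
11 | (4R)-4-(3,4,5-trimethoxybenzyl)dihydrofuran-2(3H)-one | O=C1OC[C@H](Cc2cc(OC)c(OC)c(OC)c2)C1 | intermediate
12 | syringaldehyde (4-hydroxy-3,5-dimethoxybenzaldehyde) | COc1cc(C=O)cc(OC)c1O | starting material
13 | 4-(tert-butyldimethylsilyloxy)-3,5-dimethoxybenzaldehyde | COc1cc(C=O)cc(OC)c1O[Si](C)(C)C(C)(C)C | intermediate
14 | lithium aldolate, lithium [4-(tert-butyldimethylsilyloxy)-3,5-dimethoxyphenyl][(3S,4R)-2-oxo-4-(3,4,5-trimethoxybenzyl)tetrahydrofuran-3-yl]methanolate, both carbinol epimers (not isolated) | O=C1OC[C@H](Cc2cc(OC)c(OC)c(OC)c2)[C@H]1C([O-])c1cc(OC)c(O[Si](C)(C)C(C)(C)C)c(OC)c1.[Li+] | intermediate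
15 | aldol acetate, [4-(tert-butyldimethylsilyloxy)-3,5-dimethoxyphenyl][(3S,4R)-2-oxo-4-(3,4,5-trimethoxybenzyl)tetrahydrofuran-3-yl]methyl acetate, both carbinol epimers (not isolated) | O=C1OC[C@H](Cc2cc(OC)c(OC)c(OC)c2)[C@H]1C(OC(C)=O)c1cc(OC)c(O[Si](C)(C)C(C)(C)C)c(OC)c1 | intermediate
16 | (3E,4R)-3-[4-(tert-butyldimethylsilyloxy)-3,5-dimethoxybenzylidene]-4-(3,4,5-trimethoxybenzyl)dihydrofuran-2(3H)-one | COc1cc(/C=C2/C(=O)OC[C@@H]2Cc2cc(OC)c(OC)c(OC)c2)cc(OC)c1O[Si](C)(C)C(C)(C)C | intermediate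
17 | (3E,4R)-3-(4-hydroxy-3,5-dimethoxybenzylidene)-4-(3,4,5-trimethoxybenzyl)dihydrofuran-2(3H)-one (CNP0198204.1) | COc1cc(/C=C2/C(=O)OC[C@@H]2Cc2cc(OC)c(OC)c(OC)c2)cc(OC)c1O | target

**Totals**
Total step count: 7. Longest linear sequence: 6 (steps 1, 2, 3, 4, 6, 7); step 5 is a one-step side branch.

**Three steps most likely to fail, with fallbacks**

Step 6 (one-flask aldol, acetylation, elimination). Risks are retro-aldol on warming, an E/Z mixture, and base-induced migration of the double bond into the ring, which would destroy C4. The fallback is a Horner–Wadsworth–Emmons route that sets out from lactone 11. Deprotonation with LiN(i-Pr)2 in THF at −78 °C and trapping with ClP(O)(OEt)2 gives the ketene acetal phosphate diethyl (4R)-4-(3,4,5-trimethoxybenzyl)-4,5-dihydrofuran-2-yl phosphate F4. More LiN(i-Pr)2 (2 equiv) then triggers the 1,3-phosphorus shift from O to C, and an acetic acid quench gives the α-phosphono lactone diethyl [(4S)-2-oxo-4-(3,4,5-trimethoxybenzyl)tetrahydrofuran-3-yl]phosphonate F5 as C3 epimers. Olefination of F5 with aldehyde 13 (KOt-Bu, THF, 0 °C → rt) comes back to the route at 16.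

Step 4 (ozonolysis next to an electron-rich arene, through an α-stereogenic aldehyde). Risks are over-oxidation of the trimethoxyphenyl ring and partial epimerisation of 9. The ozone-free fallback sets out from ester 8 and uses OsO4 (2 mol %), NaIO4 (4 equiv) and 2,6-lutidine in dioxane/water at rt. Osmylation gives the diol ethyl (3R)-4,5-dihydroxy-3-(3,4,5-trimethoxybenzyl)hexanoate F3, which periodate cleaves in the same flask to aldehyde 9, now isolated cold. NaBH4 in EtOH at 0 °C takes 9 to 10, and catalytic TsOH in CH2Cl2 closes the ring, coming back at 11.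

Step 1 (alkyne benzylation on the unprotected alkynol). Risks are slow coupling, oxidative alkyne dimerisation and alkyne-to-allene isomerisation of the product. The fallback sets out from alkynol 1, which is silylated (TBSCl, imidazole, DMF) to (R)-tert-butyl(but-3-yn-2-yloxy)dimethylsilane F1. Lithiation with n-BuLi in THF/DMPU at −78 °C and SN2 alkylation of the lithium acetylide with bromide 2 gives (R)-tert-butyldimethyl{[5-(3,4,5-trimethoxyphenyl)pent-3-yn-2-yl]oxy}silane F2. Bu4NF in THF removes the silyl group and comes back at 3.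

**Further compounds**
F1 | step 1 | (R)-tert-butyl(but-3-yn-2-yloxy)dimethylsilane | C[C@@H](O[Si](C)(C)C(C)(C)C)C#C
F2 | step 1 | (R)-tert-butyldimethyl{[5-(3,4,5-trimethoxyphenyl)pent-3-yn-2-yl]oxy}silane | C[C@@H](O[Si](C)(C)C(C)(C)C)C#CCc1cc(OC)c(OC)c(OC)c1
F3 | step 4 | ethyl (3R)-4,5-dihydroxy-3-(3,4,5-trimethoxybenzyl)hexanoate (threo diol, two facial diastereomers) | CC(O)C(O)[C@@H](CC(=O)OCC)Cc1cc(OC)c(OC)c(OC)c1
F4 | step 6 | diethyl (4R)-4-(3,4,5-trimethoxybenzyl)-4,5-dihydrofuran-2-yl phosphate | CCOP(=O)(OCC)OC1=C[C@@H](Cc2cc(OC)c(OC)c(OC)c2)CO1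
F5 | step 6 | diethyl [(4S)-2-oxo-4-(3,4,5-trimethoxybenzyl)tetrahydrofuran-3-yl]phosphonate (C3 epimers) | CCOP(=O)(OCC)C1C(=O)OC[C@@H]1Cc1cc(OC)c(OC)c(OC)c1
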